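**Retrosynthetic overview**
- The target comes from its dimethyl ketal; the triene is cut at C2'–C3' (Heck) into a 5-vinyl epoxyquinol ketal and an (E,E)-iododienamide that already carries the aminocyclopentenone.
- The vinyl carbinol comes from vinyl Grignard addition anti to the oxirane of an epoxyquinone monoketal, made by catalytic asymmetric nucleophilic epoxidation of the monoketal obtained by dearomatising N-acylated 3-aminophenol.
- Key disconnection: the C6–C7 bond of the acyl chain. The only non-core stereocentre is made by nickel-catalysed enantioconvergent radical coupling of a racemic ε-bromo dienoate with butylzinc bromide; the bromide itself comes from radical C–H bromination of an achiral dienoate.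
- The iododienamide comes from Takai iodo-olefination of methyl (E)-4-oxobut-2-enoate, saponification and N-acylation.
- Rings: the carbocycle is bought as the benzene ring of 3-aminophenol and dearomatised; the cyclopentenone is bought; the oxirane is the only ring built, and it is formed before the tertiary carbinol.

Assumption: 2-amino-3-hydroxycyclopent-2-en-1-one and methyl (E)-4-oxobut-2-enoate are taken as catalogue compounds, and the named Pybox antipode and cinchona salt are taken to be the ones that give the drawn configurations (otherwise the mirror-image ligand or the pseudoenantiomeric salt is used).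

**Route**

Step 1
Reactants: 1 (E)-2-methylpent-2-enal; 2 methyl hydrogen malonate
Product: 3 methyl (2E,4E)-4-methylhepta-2,4-dienoate
Conditions: piperidine (cat.), pyridine, 90 °C
Reagents that add atoms: none
Why: Knoevenagel–Doebner condensation of the enal with the malonic half-ester, with loss of CO2, gives the thermodynamically favoured (2E) enoate and leaves the (E) trisubstituted alkene of 1 untouched.

Step 2
Reactants: 3 methyl (2E,4E)-4-methylhepta-2,4-dienoate
Product: 4 racemic methyl (2E,4E)-6-bromo-4-methylhepta-2,4-dienoate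
Conditions: NBS (1.05 equiv), AIBN (cat.), PhCF3, 85 °C
Reagents that add atoms: N-bromosuccinimide, O=C1CCC(=O)N1Br
Why: Wohl–Ziegler radical bromination, in which the bromine atom abstracts the C6–H because that radical is a pentadienyl radical conjugated to the ester (the C4-methyl radical is only cross-conjugated), and bromine transfer at C6 keeps the dienoate conjugated as with methyl sorbate; the new centre may be racemic because step 3 is stereoconvergent.

Step 3
Reactants: 4 racemic methyl (2E,4E)-6-bromo-4-methylhepta-2,4-dienoate; 5 butylzinc bromide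
Product: 7 methyl (2E,4E,6R)-4,6-dimethyldeca-2,4-dienoate, via racemic allylic chloride 6 (not isolated)
Conditions: LiCl (3 equiv), DMA, 23 °C, 1 h; then 5 (1.6 equiv), NiCl2·DME (5 mol%), (S,S)-2,6-bis[4-(2-phenylethyl)-4,5-dihydrooxazol-2-yl]pyridine (5.5 mol%), NaCl, DMA/DMF, −10 °C, 24 h
Reagents that add atoms: none
Why: Proposed new method: bromide–chloride exchange gives the secondary allylic chloride 6, monovalent nickel abstracts its halogen to give a planar ester-conjugated pentadienyl radical so that both enantiomers and any allylic or E/Z isomers converge, and the radical is captured by the chiral (Pybox)Ni–Bu complex, whose trivalent nickel intermediate eliminates reductively at the less hindered C6 terminus (this keeps the dienoate conjugated and sets C6 as R under ligand control); the closest known reaction is the nickel/Pybox-catalysed enantioconvergent Negishi coupling of racemic secondary allylic chlorides, γ-chloro enoates included, with alkylzinc halides.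

Step 4
Reactants: 7 methyl (2E,4E,6R)-4,6-dimethyldeca-2,4-dienoate; 8 3-aminophenol
Product: 9 (2E,4E,6R)-N-(3-hydroxyphenyl)-4,6-dimethyldeca-2,4-dienamide
Conditions: 8 (1.5 equiv), AlMe3 (3.0 equiv), toluene/THF, 0 → 80 °C; then 1 M HCl
Reagents that add atoms: none
Why: Weinreb-type aminolysis, in which the aluminium anilide Me2Al–NHAr formed from 8 and AlMe3 attacks the ester carbonyl in 1,2-fashion while the aluminium phenoxide stays unreactive and is freed on work-up; the C6 stereocentre is remote from every reacting centre.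

Step 5
Reactants: 9 (2E,4E,6R)-N-(3-hydroxyphenyl)-4,6-dimethyldeca-2,4-dienamide
Product: 11 (2E,4E,6R)-N-(6,6-dimethoxy-3-oxocyclohexa-1,4-dien-1-yl)-4,6-dimethyldeca-2,4-dienamide, via p-methoxyphenol anilide 10 (not isolated)
Conditions: PhI(OAc)2 (2.2 equiv), MeOH, 0 °C → rt
Reagents that add atoms: methanol, CO
Why: Oxidative dearomatisation with trivalent iodine, in which the first equivalent methoxylates the position para to the phenol OH (also activated by the ortho amide) to give 10 and the second converts this p-methoxyphenol into the p-quinone monoketal, placing the ketal next to C–N and leaving the other carbonyl free.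

Step 6
Reactants: 11 (2E,4E,6R)-N-(6,6-dimethoxy-3-oxocyclohexa-1,4-dien-1-yl)-4,6-dimethyldeca-2,4-dienamide
Product: 12 (2E,4E,6R)-N-[(1S,6R)-2,2-dimethoxy-5-oxo-7-oxabicyclo[4.1.0]hept-3-en-3-yl]-4,6-dimethyldeca-2,4-dienamide
Conditions: t-BuOOH, NaOH (aq), N-benzylcinchoninium chloride (10 mol%), toluene, 0 °C → rt
Reagents that add atoms: tert-butyl hydroperoxide, CC(C)(C)OO
Why: Weitz–Scheffer nucleophilic epoxidation under chiral phase-transfer catalysis (Wynberg type), in which the peroxide anion attacks only the unsubstituted enone (the other β-carbon is a vinylogous amide) and the cinchona ion pair selects the alkene face, setting C1 as S and C6 as R; the minor diastereomer is removed by crystallisation or chromatography.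

Step 7
Reactants: 12 (2E,4E,6R)-N-[(1S,6R)-2,2-dimethoxy-5-oxo-7-oxabicyclo[4.1.0]hept-3-en-3-yl]-4,6-dimethyldeca-2,4-dienamide; 13 vinylmagnesium bromide
Product: 14 (2E,4E,6R)-N-[(1S,5S,6R)-5-ethenyl-5-hydroxy-2,2-dimethoxy-7-oxabicyclo[4.1.0]hept-3-en-3-yl]-4,6-dimethyldeca-2,4-dienamide
Conditions: 13 (3 equiv), THF, −78 → −40 °C; aq NH4Cl
Reagents that add atoms: none
Why: Grignard 1,2-addition, in which the first equivalent deprotonates the amide N–H and the next adds to the ketone from the face opposite the oxirane oxygen, setting C5 as S with the hydroxyl syn to the epoxide, as in alkenyllithium additions to this ring system.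

Step 8
Reactants: 15 methyl (E)-4-oxobut-2-enoate; 16 iodoform
Product: 17 methyl (2E,4E)-5-iodopenta-2,4-dienoate
Conditions: CrCl2 (6 equiv), THF, 0 °C → rt
Reagents that add atoms: none
Why: Takai iodo-olefination, in which the geminal dichromium reagent ICH(CrCl2)2 formed from CHI3 and CrCl2 adds to the aldehyde only (the ester is inert) and elimination gives the (E)-vinyl iodide.

Step 9
Reactants: 17 methyl (2E,4E)-5-iodopenta-2,4-dienoate
Product: 18 (2E,4E)-5-iodopenta-2,4-dienoic acid
Conditions: LiOH, THF/H2O, 0 °C; then 1 M HCl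
Reagents that add atoms: lithium hydroxide, [Li+].[OH-]
Why: Ester saponification, to which the vinyl iodide and the diene geometry are stable at 0 °C.

Step 10
Reactants: 18 (2E,4E)-5-iodopenta-2,4-dienoic acid; 19 2-amino-3-hydroxycyclopent-2-en-1-one
Product: 21 (2E,4E)-N-(2-hydroxy-5-oxocyclopent-1-en-1-yl)-5-iodopenta-2,4-dienamide, via iododienoyl chloride 20 (not isolated)
Conditions: (COCl)2, DMF (cat.), CH2Cl2, 0 °C → rt; evaporate; then 19, pyridine, THF, 0 °C → rt
Reagents that add atoms: none
Why: Acid chloride formation followed by N-acylation of the aminoenol, in which any O-acyl product rearranges to the more stable N-acyl enaminone.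

Step 11
Reactants: 14 (2E,4E,6R)-N-[(1S,5S,6R)-5-ethenyl-5-hydroxy-2,2-dimethoxy-7-oxabicyclo[4.1.0]hept-3-en-3-yl]-4,6-dimethyldeca-2,4-dienamide; 21 (2E,4E)-N-(2-hydroxy-5-oxocyclopent-1-en-1-yl)-5-iodopenta-2,4-dienamide
Product: 22 (2E,4E,6R)-N-[(1S,5S,6R)-5-hydroxy-5-[(1E,3E,5E)-7-[(2-hydroxy-5-oxocyclopent-1-en-1-yl)amino]-7-oxohepta-1,3,5-trien-1-yl]-2,2-dimethoxy-7-oxabicyclo[4.1.0]hept-3-en-3-yl]-4,6-dimethyldeca-2,4-dienamide
Conditions: Pd(OAc)2 (10 mol%), K2CO3, Bu4NCl, DMF, 30 °C, dark; pH 5 buffer work-up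
Reagents that add atoms: none
Why: Mizoroki–Heck coupling under Jeffery conditions, in which zerovalent palladium adds the dienyl iodide with retention, insertion takes place at the CH2 terminus of the only monosubstituted alkene of 14, and syn β-hydride elimination (the carbinol carbon carries no hydrogen) gives the all-E triene without touching a stereocentre.

Step 12
Reactants: 22 (2E,4E,6R)-N-[(1S,5S,6R)-5-hydroxy-5-[(1E,3E,5E)-7-[(2-hydroxy-5-oxocyclopent-1-en-1-yl)amino]-7-oxohepta-1,3,5-trien-1-yl]-2,2-dimethoxy-7-oxabicyclo[4.1.0]hept-3-en-3-yl]-4,6-dimethyldeca-2,4-dienamide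
Product: 23 (2E,4E,6R)-N-[(1S,5S,6R)-5-hydroxy-5-[(1E,3E,5E)-7-[(2-hydroxy-5-oxocyclopent-1-en-1-yl)amino]-7-oxohepta-1,3,5-trien-1-yl]-2-oxo-7-oxabicyclo[4.1.0]hept-3-en-3-yl]-4,6-dimethyldeca-2,4-dienamide
Conditions: montmorillonite K10 (acid-treated clay, idealised Al2Si4O10(OH)2·nH2O), wet CH2Cl2, rt
Reagents that add atoms: water, O
Why: Acid-catalysed ketal hydrolysis on the solid acid unmasks the C2 ketone under conditions mild enough to leave the oxirane, the tertiary alcohol and all three stereocentres of the ring untouched.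

**Compound list**
1 | (E)-2-methylpent-2-enal | CC/C=C(\C)C=O | starting material
2 | methyl hydrogen malonate | COC(=O)CC(=O)O | starting material
3 | methyl (2E,4E)-4-methylhepta-2,4-dienoate | CC/C=C(\C)/C=C/C(=O)OC | intermediate
4 | racemic methyl (2E,4E)-6-bromo-4-methylhepta-2,4-dienoate | CC(Br)/C=C(\C)/C=C/C(=O)OC | intermediate
5 | butylzinc bromide | CCCC[Zn]Br | starting material
6 | racemic methyl (2E,4E)-6-chloro-4-methylhepta-2,4-dienoate | CC(Cl)/C=C(\C)/C=C/C(=O)OC | intermediate (not isolated)
7 | methyl (2E,4E,6R)-4,6-dimethyldeca-2,4-dienoate | CCCC[C@@H](C)/C=C(\C)/C=C/C(=O)OC | intermediate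
8 | 3-aminophenol | Nc1cccc(O)c1 | starting material
9 | (2E,4E,6R)-N-(3-hydroxyphenyl)-4,6-dimethyldeca-2,4-dienamide | CCCC[C@@H](C)/C=C(\C)/C=C/C(=O)Nc1cccc(O)c1 | intermediate
10 | (2E,4E,6R)-N-(5-hydroxy-2-methoxyphenyl)-4,6-dimethyldeca-2,4-dienamide | CCCC[C@@H](C)/C=C(\C)/C=C/C(=O)Nc1cc(O)ccc1OC | intermediate (not isolated)
11 | (2E,4E,6R)-N-(6,6-dimethoxy-3-oxocyclohexa-1,4-dien-1-yl)-4,6-dimethyldeca-2,4-dienamide | CCCC[C@@H](C)/C=C(\C)/C=C/C(=O)NC1=CC(=O)C=CC1(OC)OC | intermediate
12 | (2E,4E,6R)-N-[(1S,6R)-2,2-dimethoxy-5-oxo-7-oxabicyclo[4.1.0]hept-3-en-3-yl]-4,6-dimethyldeca-2,4-dienamide | CCCC[C@@H](C)/C=C(\C)/C=C/C(=O)NC1=CC(=O)[C@@H]2O[C@@H]2C1(OC)OC | intermediate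
13 | vinylmagnesium bromide | C=C[Mg]Br | starting material
14 | (2E,4E,6R)-N-[(1S,5S,6R)-5-ethenyl-5-hydroxy-2,2-dimethoxy-7-oxabicyclo[4.1.0]hept-3-en-3-yl]-4,6-dimethyldeca-2,4-dienamide | CCCC[C@@H](C)/C=C(\C)/C=C/C(=O)NC1=C[C@@](O)(C=C)[C@@H]2O[C@@H]2C1(OC)OC | intermediate
15 | methyl (E)-4-oxobut-2-enoate | COC(=O)/C=C/C=O | starting material
16 | iodoform | IC(I)I | starting material
17 | methyl (2E,4E)-5-iodopenta-2,4-dienoate | COC(=O)/C=C/C=C/I | intermediate
18 | (2E,4E)-5-iodopenta-2,4-dienoic acid | OC(=O)/C=C/C=C/I | intermediate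
19 | 2-amino-3-hydroxycyclopent-2-en-1-one | NC1=C(O)CCC1=O | starting material
20 | (2E,4E)-5-iodopenta-2,4-dienoyl chloride | ClC(=O)/C=C/C=C/I | intermediate (not isolated)
21 | (2E,4E)-N-(2-hydroxy-5-oxocyclopent-1-en-1-yl)-5-iodopenta-2,4-dienamide | O=C(/C=C/C=C/I)NC1=C(O)CCC1=O | intermediate
22 | (2E,4E,6R)-N-[(1S,5S,6R)-5-hydroxy-5-[(1E,3E,5E)-7-[(2-hydroxy-5-oxocyclopent-1-en-1-yl)amino]-7-oxohepta-1,3,5-trien-1-yl]-2,2-dimethoxy-7-oxabicyclo[4.1.0]hept-3-en-3-yl]-4,6-dimethyldeca-2,4-dienamide | CCCC[C@@H](C)/C=C(\C)/C=C/C(=O)NC1=C[C@@](O)(/C=C/C=C/C=C/C(=O)NC2=C(O)CCC2=O)[C@@H]2O[C@@H]2C1(OC)OC | intermediate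
23 | (2E,4E,6R)-N-[(1S,5S,6R)-5-hydroxy-5-[(1E,3E,5E)-7-[(2-hydroxy-5-oxocyclopent-1-en-1-yl)amino]-7-oxohepta-1,3,5-trien-1-yl]-2-oxo-7-oxabicyclo[4.1.0]hept-3-en-3-yl]-4,6-dimethyldeca-2,4-dienamide | CCCC[C@@H](C)/C=C(C)/C=C/C(=O)NC1=C[C@@](O)(/C=C/C=C/C=C/C(=O)NC2=C(O)CCC2=O)[C@@H]2O[C@@H]2C1=O | target

**Step count and risks**
Total steps: 12. Longest linear sequence: 9 (steps 1–7, 11, 12); steps 8–10 form the convergent branch.

Three steps most likely to fail:

- **Step 3.** The ε-halo dienoate with a trisubstituted alkene lies outside the tested substrate range. Elimination to the trienoate, attack at C4 or C2, or low enantioselectivity are possible. The fallback makes the stereocentre before the diene, sets out from 2 (which then meets a chiral enal instead of 1) and comes back at 7. Bought hex-1-ene is methylaluminated (Me3Al, (−)-bis(1-neomenthylindenyl)zirconium dichloride, CH2Cl2; then O2) to (R)-2-methylhexan-1-ol F1, with the ee raised by lipase-catalysed acetylation if needed. F1 is oxidised with Dess–Martin periodinane to (R)-2-methylhexanal F2, which is olefinated with Ph3P=C(CH3)CHO to (2E,4R)-2,4-dimethyloct-2-enal F3. F3 is condensed with 2 under the step 1 conditions to give 7.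

- **Step 5.** The first oxidation of a phenol with a free para position can divert to ortho-quinol ethers or to a benzoxazole through the neighbouring amide. The fallback sets out from 9 and comes back at 11. Teuber oxidation with Fremy's salt (KO3S)2NO gives (2E,4E,6R)-N-(3,6-dioxocyclohexa-1,4-dien-1-yl)-4,6-dimethyldeca-2,4-dienamide F4. Reduction with Na2S2O4 gives (2E,4E,6R)-N-(2,5-dihydroxyphenyl)-4,6-dimethyldeca-2,4-dienamide F5, and O-methylation (Me2SO4, K2CO3, acetone) gives (2E,4E,6R)-N-(2,5-dimethoxyphenyl)-4,6-dimethyldeca-2,4-dienamide F6. F6 is oxidised with PhI(OAc)2 in MeOH, the transformation for which 2,5-dimethoxyanilides are the established substrates, to 11.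

- **Step 11.** The acidic enol of 21 and the base-sensitive epoxy ketal may poison or degrade under Heck conditions. The fallback replaces the Heck union by a Stille union, sets out from 12 and comes back at 22. Compound 12 is treated with (E)-2-(tributylstannyl)ethenyllithium (from (E)-1,2-bis(tributylstannyl)ethene and n-BuLi, THF, −78 °C; addition anti to the oxirane) to give (2E,4E,6R)-N-[(1S,5R,6R)-5-hydroxy-2,2-dimethoxy-5-[(E)-2-(tributylstannyl)ethenyl]-7-oxabicyclo[4.1.0]hept-3-en-3-yl]-4,6-dimethyldeca-2,4-dienamide F7. The descriptor at C5 changes only because tin raises the priority of the side chain; the geometry is that of 14. F7 is coupled with 21 (PdCl2(MeCN)2, DMF, rt) to give 22.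

**Further compounds**
F1 | step 3 | (R)-2-methylhexan-1-ol | CCCC[C@@H](C)CO
F2 | step 3 | (R)-2-methylhexanal | CCCC[C@@H](C)C=O
F3 | step 3 | (2E,4R)-2,4-dimethyloct-2-enal | CCCC[C@@H](C)/C=C(\C)C=O
F4 | step 5 | (2E,4E,6R)-N-(3,6-dioxocyclohexa-1,4-dien-1-yl)-4,6-dimethyldeca-2,4-dienamide | CCCC[C@@H](C)/C=C(\C)/C=C/C(=O)NC1=CC(=O)C=CC1=O
F5 | step 5 | (2E,4E,6R)-N-(2,5-dihydroxyphenyl)-4,6-dimethyldeca-2,4-dienamide | CCCC[C@@H](C)/C=C(\C)/C=C/C(=O)Nc1cc(O)ccc1O
F6 | step 5 | (2E,4E,6R)-N-(2,5-dimethoxyphenyl)-4,6-dimethyldeca-2,4-dienamide | CCCC[C@@H](C)/C=C(\C)/C=C/C(=O)Nc1cc(OC)ccc1OC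
F7 | step 11 | (2E,4E,6R)-N-[(1S,5R,6R)-5-hydroxy-2,2-dimethoxy-5-[(E)-2-(tributylstannyl)ethenyl]-7-oxabicyclo[4.1.0]hept-3-en-3-yl]-4,6-dimethyldeca-2,4-dienamide | CCCC[C@@H](C)/C=C(\C)/C=C/C(=O)NC1=C[C@@](O)(/C=C/[Sn](CCCC)(CCCC)CCCC)[C@@H]2O[C@@H]2C1(OC)OC
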